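Take a small charge of catalyst, 0.15 mol% of Z on G, and count G as a fraction g of its charge and each catalyst form as a fraction of the Z charged.

G 0.80 M; Z 0.15 mol%

    G.Z → Z + J (k1 = 2.6 s⁻¹)
    G + Z ⇌ G.Z (K2 = 0.94 M⁻¹, k2 = 140 M⁻¹ s⁻¹)
    Z ⇌ X (K3 = 3.4, k3 = 0.018 s⁻¹)

* the form that holds most of the catalyst when 20% of the G are converted (G.Z / X / Z)
* its share of the catalyst then

Reckon first by hand. G.Z falls back to G + Z at 149 s⁻¹, faster than it goes on to J at 2.6 s⁻¹, so treat step 2 as a pre-equilibrium. At 20% conversion, G.Z over Z is then 0.602, and the free part of the working catalyst is f = 0.624.

Z also leaks into X, which stands outside the working round (off-cycle). With step 3 in balance, X holds 68.0% of the catalyst. Call this the parked share, the fraction of the catalyst in X when step 3 balances at the present g.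

Now ask whether X gets there in time. Step 3 relaxes at 0.992 min⁻¹, so the working fraction falls exponentially towards 32.0%. Integrating the rate of step 1 in closed form, with step 2 in balance, shows that this conversion needs a time integral of the working fraction of 2.12 min. The early decay supplies part of that integral, which gives a time of 4.49 min, or 4.45 relaxation times. My answer is therefore X, at 67.2%.

The forecast also names X, at 67%, holding that “X has nearly reached its quasi-equilibrium”.

The simulation gives X at 66.9%, with 20.8% in Z and 12.3% in G.Z. This flask took 4.42 min to reach 20% conversion, which is 4.38 relaxation times at 0.992 min⁻¹, and X stood 1.1 percentage points below the parked share. Later in the same flask, with a fraction 0.7 of the G converted, the free part is 0.816 and the parked share comes to 73.5%, while X reads 73.5% at 31.3 min.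

The rate constants are those of an exercise; the run is a simulation.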